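The route rests on opening ring D, the tetramethylcyclohexenetrione, between C1′ (the ring carbon that bears the side-chain methine C1″) and the adjacent carbonyl carbon C6′. Since C3′ and C5′ are quaternary, the open chain has a single enolizable CH2, next to the already configured methine. One Dieckmann condensation therefore closes ring D without any regiochemical choice and delivers the whole triketone side chain on the protected ring A. The precursor is an acyclic methyl 2,2,4,4-tetramethyl-3,5-dioxo ester whose carbon β to the terminal ketone carries isobutyl and a 2,6-bis(benzyloxy)-4-methoxy-3-methylphenyl group with one free ring carbon. The chromanone ring C, whose C2 centre would not survive alkoxide, is added only after this closure.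

Key step: step 8

Locants: rings A and C carry chromanone numbers (O1, C2–C4, C4a, C5–C8, C8a). Ring D carries primed numbers (C1′ bears the side chain, C2′ the enol OH, C3′ and C5′ are CMe2, C4′ and C6′ are C=O). C1″ is the methine. In 10 and 12 the chain is numbered from the ester carbon C1 to the aryl-bearing carbon C7.

Design remarks:
- Methyl 2,2,4,4-tetramethyl-3,5-dioxohexanoate is not used as an aldol partner, because its own enolate would undergo the ring D closure. The aryl–CH=CH unit is attached to keto ester 7 as an acid chloride instead.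
- With three identical ethers, two hydroxyls would end up ortho to the C4 carbonyl and either could close ring C. O5 is therefore carried as a methyl ether and O1/O7 as benzyl ethers, and only the benzyl ether ortho to the new acyl group is released before the annulation.
- The ring D closure is 6-(enolendo)-exo-trig, since the enolate double bond lies inside the new ring.

Assumption: the sense of induction of the chiral ligand in step 11 is assigned by analogy with simpler chromones; if the first run shows the opposite sense, the antipodal ligand is used and nothing else changes. In step 7 the ligand is defined as the enantiomer that gives 7R, as judged from the first run.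

Step 1
Reactants: 1 2,4,6-trihydroxytoluene
Product: 2 2,4,6-trihydroxy-3-methylbenzaldehyde
Conditions: POCl3, DMF, EtOAc, 0 °C to rt; then H2O, 60 °C
Reagents that add atoms: N,N-dimethylformamide CN(C)C=O; water O
Why: Vilsmeier–Haack formylation of the strongly activated triol should take place once, at either of the two equivalent free ring carbons, because the first formyl group deactivates the ring towards a second attack.

Step 2
Reactants: 2 2,4,6-trihydroxy-3-methylbenzaldehyde
Product: 3 2,6-dihydroxy-4-methoxy-3-methylbenzaldehyde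
Conditions: MeI (1.05 equiv), K2CO3 (1.0 equiv), acetone, 0 °C to rt
Reagents that add atoms: iodomethane CI
Why: Williamson O-methylation with one equivalent of base and iodomethane should select the 4-hydroxyl, which is para to the formyl group, the most acidic of the three and the only one that cannot be held in a hydrogen bond by the carbonyl oxygen.

Step 3
Reactants: 3 2,6-dihydroxy-4-methoxy-3-methylbenzaldehyde
Product: 4 2,6-bis(benzyloxy)-4-methoxy-3-methylbenzaldehyde
Conditions: BnBr (2.5 equiv), K2CO3 (3 equiv), DMF, 60 °C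
Reagents that add atoms: benzyl bromide BrCc1ccccc1
Why: Exhaustive Williamson O-benzylation in a dipolar aprotic solvent at 60 °C should cap both hydrogen-bonded ortho-hydroxyls, O-alkylation being the normal course for formyl-deactivated phloroglucinols under these conditions.

Step 4
Reactants: 4 2,6-bis(benzyloxy)-4-methoxy-3-methylbenzaldehyde
Product: 5 (E)-3-[2,6-bis(benzyloxy)-4-methoxy-3-methylphenyl]prop-2-enoic acid
Conditions: CH2(CO2H)2, pyridine, piperidine (cat.), 100 °C
Reagents that add atoms: malonic acid OC(=O)CC(O)=O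
Why: Knoevenagel–Doebner condensation with decarboxylation is an established route from 2,6-dialkoxybenzaldehydes to cinnamic acids and should give the E-alkene, the thermodynamically favoured geometry of the decarboxylative elimination.

Step 5
Reactants: 6 2,2,4,4-tetramethylcyclobutane-1,3-dione
Product: 7 methyl 2,2,4-trimethyl-3-oxopentanoate
Conditions: NaOMe (cat.), MeOH, reflux
Reagents that add atoms: methanol CO
Why: Methoxide-catalysed alcoholysis of the strained dione (addition to a ring carbonyl followed by retro-Claisen ring opening) is a long-established reaction that should give the keto ester, whose isopropyl C–H is its only enolizable position.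

Step 6
Reactants: 5 (E)-3-[2,6-bis(benzyloxy)-4-methoxy-3-methylphenyl]prop-2-enoic acid; 7 methyl 2,2,4-trimethyl-3-oxopentanoate
Product: 10 methyl (E)-7-[2,6-bis(benzyloxy)-4-methoxy-3-methylphenyl]-2,2,4,4-tetramethyl-3,5-dioxohept-6-enoate, via acid chloride 8 (not isolated), via lithium enolate 9 (not isolated)
Conditions: 5, (COCl)2, DMF (cat.), CH2Cl2, 0 °C to rt, then evaporation (gives 8); separately 7, LiN(iPr)2, THF, −78 to 0 °C (gives 9); 9 added to 8, THF, −78 °C
Reagents that add atoms: none
Why: Claisen-type C-acylation of a ketone lithium enolate by an acid chloride, the reaction type used for 2,2-disubstituted 1,3-diketones, should join the two halves at the single enolizable carbon of 7, with inverse addition at −78 °C and a conjugated, non-enolizable acid chloride favouring attack through carbon and leaving a product that has no acidic hydrogen.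

Step 7
Reactants: 10 methyl (E)-7-[2,6-bis(benzyloxy)-4-methoxy-3-methylphenyl]-2,2,4,4-tetramethyl-3,5-dioxohept-6-enoate; 11 isobutylmagnesium bromide
Product: 12 methyl (7R)-7-[2,6-bis(benzyloxy)-4-methoxy-3-methylphenyl]-2,2,4,4,9-pentamethyl-3,5-dioxodecanoate
Conditions: CuBr·SMe2 (5 mol%), 1-[2-(diphenylphosphino)ferrocenyl]ethyldicyclohexylphosphine (Josiphos, 6 mol%, enantiomer chosen for the configuration of 12), 11 (1.3 equiv, slow addition), tBuOMe, −78 °C; sat. aq. NH4Cl at −78 °C
Reagents that add atoms: none
Why: Copper-catalysed asymmetric conjugate addition of a Grignard reagent to an acyclic E-enone should deliver isobutyl to the Re face of C7 under control of the chiral ferrocenyl diphosphine and so set the 7R centre, while quaternary C4 shields the C5 carbonyl from 1,2-addition and the cold quench frees the ketone before its magnesium enolate can cyclize.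

Step 8
Reactants: 12 methyl (7R)-7-[2,6-bis(benzyloxy)-4-methoxy-3-methylphenyl]-2,2,4,4,9-pentamethyl-3,5-dioxodecanoate
Product: 13 2-{(1S)-1-[2,6-bis(benzyloxy)-4-methoxy-3-methylphenyl]-3-methylbutyl}-3-hydroxy-4,4,6,6-tetramethylcyclohex-2-ene-1,5-dione
Conditions: KOtBu (2.2 equiv), THF, 0 °C to rt; 1 M aq. HCl
Reagents that add atoms: none
Why: KOtBu deprotonates C6 of 12, the only carbon with an acidic hydrogen because C2 and C4 are quaternary, and the enolate carbon adds to the C1 ester carbonyl to form the C6–C1 bond (C1′–C6′ of ring D); expulsion of methoxide gives the 2-substituted triketone, whose immediate deprotonation to a delocalised enolate makes the sequence irreversible. The closest known reaction is the Dieckmann (intramolecular Claisen) condensation of 2,2,4,4-tetramethyl-3,5-dioxo esters to 4,4,6,6-tetramethylcyclohexane-1,3,5-triones. Ring D closes in the 6-(enolendo)-exo-trig mode, the C5–C6 enolate double bond lying inside the new ring and the ester carbonyl outside it, and the closure is helped by the gem-dialkyl effect of both quaternary carbons. No stereocentre is formed; C7 is β to the ketone in 12 and attached to an electron-rich enolate carbon in the product, so it is never acidic and should keep its configuration (7R becomes 1″S only because the substituent priorities change). The step needs C-acylation instead of O-acylation of the ambident enolate and no retro-Claisen cleavage of the 1,3-diketone: O-attack would give an enol lactone that alkoxide reopens, whereas only C-attack ends in the stabilised enolate, and the bulky, weakly nucleophilic base at 0 °C together with the flanking quaternary carbons protects the C3 carbonyl.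

Step 9
Reactants: 13 2-{(1S)-1-[2,6-bis(benzyloxy)-4-methoxy-3-methylphenyl]-3-methylbutyl}-3-hydroxy-4,4,6,6-tetramethylcyclohex-2-ene-1,5-dione
Product: 15 2-{(1S)-1-[3-acetyl-6-(benzyloxy)-2-hydroxy-4-methoxy-5-methylphenyl]-3-methylbutyl}-3-hydroxy-4,4,6,6-tetramethylcyclohex-2-ene-1,5-dione, via dibenzyl aryl methyl ketone 14 (not isolated)
Conditions: AcCl (1.2 equiv), TiCl4 (2.5 equiv), CH2Cl2, −78 °C; then BCl3 (1.1 equiv), −78 °C; H2O
Reagents that add atoms: acetyl chloride CC(Cl)=O
Why: Friedel–Crafts acylation can only take place at the single unsubstituted carbon of the electron-rich ring, and BCl3 then removes by chelation to the new carbonyl the one benzyl ether ortho to it (the methyl ether on the other side is inert at −78 °C), so that the future O1 is the only free phenol.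

Step 10
Reactants: 15 2-{(1S)-1-[3-acetyl-6-(benzyloxy)-2-hydroxy-4-methoxy-5-methylphenyl]-3-methylbutyl}-3-hydroxy-4,4,6,6-tetramethylcyclohex-2-ene-1,5-dione
Product: 17 7-(benzyloxy)-8-[(1S)-1-(2-hydroxy-3,3,5,5-tetramethyl-4,6-dioxocyclohex-1-en-1-yl)-3-methylbutyl]-5-methoxy-6-methyl-4H-chromen-4-one, via 2-hydroxychromanone 16 (not isolated)
Conditions: HCO2Et (10 equiv), NaH (5 equiv), THF, 0 °C to rt; then 2 M aq. HCl, THF, 40 °C
Reagents that add atoms: ethyl formate CCOC=O
Why: Claisen formylation of the methyl ketone enolate (the triketone and the phenol are held as unreactive sodium salts) followed by acid-induced ring closure through the only free ortho-hydroxyl and dehydration is the classical chromone annulation of 2-hydroxyacetophenones and should fix O1 and C2–C3 of ring C without ambiguity.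

Step 11
Reactants: 17 7-(benzyloxy)-8-[(1S)-1-(2-hydroxy-3,3,5,5-tetramethyl-4,6-dioxocyclohex-1-en-1-yl)-3-methylbutyl]-5-methoxy-6-methyl-4H-chromen-4-one; 18 phenylboronic acid
Product: 19 (2R)-7-(benzyloxy)-8-[(1S)-1-(2-hydroxy-3,3,5,5-tetramethyl-4,6-dioxocyclohex-1-en-1-yl)-3-methylbutyl]-5-methoxy-6-methyl-2-phenyl-2,3-dihydro-4H-chromen-4-one
Conditions: [RhCl(C2H4)2]2 (3 mol%), (R)-2,2′-bis[bis(3,4,5-trifluorophenyl)phosphino]-6,6′-dimethoxy-1,1′-biphenyl (7 mol%), 18 (3 equiv), K3PO4 (1.5 equiv), toluene/H2O 10:1, 30–40 °C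
Reagents that add atoms: none
Why: Rhodium-catalysed asymmetric 1,4-addition of an arylboronic acid to a chromone should transfer phenyl to C2 on the face chosen by the electron-poor atropisomeric diphosphine (catalyst control, giving 2R independently of the remote C1″ centre), the triketone being carried as its potassium enolate and the weak base and low temperature protecting the new C2–O1 bond from retro-oxa-Michael opening.

Step 12
Reactants: 19 (2R)-7-(benzyloxy)-8-[(1S)-1-(2-hydroxy-3,3,5,5-tetramethyl-4,6-dioxocyclohex-1-en-1-yl)-3-methylbutyl]-5-methoxy-6-methyl-2-phenyl-2,3-dihydro-4H-chromen-4-one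
Product: 20 (2R)-5,7-dihydroxy-8-[(1S)-1-(2-hydroxy-3,3,5,5-tetramethyl-4,6-dioxocyclohex-1-en-1-yl)-3-methylbutyl]-6-methyl-2-phenyl-2,3-dihydro-4H-chromen-4-one
Conditions: BCl3 (6 equiv), C6HMe5 (3 equiv), CH2Cl2, −78 to 0 °C; H2O
Reagents that add atoms: none
Why: Ether cleavage by BCl3 with pentamethylbenzene as benzyl-cation trap should remove the O7 benzyl group at −78 °C and, on warming, the O5 methyl group through chelation to the C4 carbonyl (the selective peri-demethylation known for 5-methoxyflavanones), conditions under which the C2–O1 bond and both stereocentres should persist.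

Compound list
1 | 2,4,6-trihydroxytoluene | Cc1c(O)cc(O)cc1O | starting material
2 | 2,4,6-trihydroxy-3-methylbenzaldehyde | Cc1c(O)cc(O)c(C=O)c1O | intermediate
3 | 2,6-dihydroxy-4-methoxy-3-methylbenzaldehyde | COc1cc(O)c(C=O)c(O)c1C | intermediate
4 | 2,6-bis(benzyloxy)-4-methoxy-3-methylbenzaldehyde | COc1cc(OCc2ccccc2)c(C=O)c(OCc2ccccc2)c1C | intermediate
5 | (E)-3-[2,6-bis(benzyloxy)-4-methoxy-3-methylphenyl]prop-2-enoic acid | COc1cc(OCc2ccccc2)c(/C=C/C(=O)O)c(OCc2ccccc2)c1C | intermediate
6 | 2,2,4,4-tetramethylcyclobutane-1,3-dione | CC1(C)C(=O)C(C)(C)C1=O | starting material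
7 | methyl 2,2,4-trimethyl-3-oxopentanoate | COC(=O)C(C)(C)C(=O)C(C)C | intermediate
8 | (E)-3-[2,6-bis(benzyloxy)-4-methoxy-3-methylphenyl]prop-2-enoyl chloride | COc1cc(OCc2ccccc2)c(/C=C/C(=O)Cl)c(OCc2ccccc2)c1C | intermediate (not isolated)
9 | lithium 1-methoxy-2,2,4-trimethyl-1-oxopent-3-en-3-olate (lithium enolate of 7) | COC(=O)C(C)(C)C(O[Li])=C(C)C | intermediate (not isolated)
10 | methyl (E)-7-[2,6-bis(benzyloxy)-4-methoxy-3-methylphenyl]-2,2,4,4-tetramethyl-3,5-dioxohept-6-enoate | COc1cc(OCc2ccccc2)c(/C=C/C(=O)C(C)(C)C(=O)C(C)(C)C(=O)OC)c(OCc2ccccc2)c1C | intermediate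
11 | isobutylmagnesium bromide | CC(C)C[Mg]Br | starting material
12 | methyl (7R)-7-[2,6-bis(benzyloxy)-4-methoxy-3-methylphenyl]-2,2,4,4,9-pentamethyl-3,5-dioxodecanoate | COC(=O)C(C)(C)C(=O)C(C)(C)C(=O)C[C@@H](CC(C)C)c1c(OCc2ccccc2)cc(OC)c(C)c1OCc1ccccc1 | intermediate
13 | 2-{(1S)-1-[2,6-bis(benzyloxy)-4-methoxy-3-methylphenyl]-3-methylbutyl}-3-hydroxy-4,4,6,6-tetramethylcyclohex-2-ene-1,5-dione | Cc1c(OC)cc(OCc2ccccc2)c([C@H](CC(C)C)C3=C(O)C(C)(C)C(=O)C(C)(C)C3=O)c1OCc1ccccc1 | intermediate
14 | 2-{(1S)-1-[3-acetyl-2,6-bis(benzyloxy)-4-methoxy-5-methylphenyl]-3-methylbutyl}-3-hydroxy-4,4,6,6-tetramethylcyclohex-2-ene-1,5-dione | COc1c(C(C)=O)c(OCc2ccccc2)c([C@H](CC(C)C)C3=C(O)C(C)(C)C(=O)C(C)(C)C3=O)c(OCc2ccccc2)c1C | intermediate (not isolated)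
15 | 2-{(1S)-1-[3-acetyl-6-(benzyloxy)-2-hydroxy-4-methoxy-5-methylphenyl]-3-methylbutyl}-3-hydroxy-4,4,6,6-tetramethylcyclohex-2-ene-1,5-dione | COc1c(C(C)=O)c(O)c([C@H](CC(C)C)C3=C(O)C(C)(C)C(=O)C(C)(C)C3=O)c(OCc2ccccc2)c1C | intermediate
16 | 7-(benzyloxy)-2-hydroxy-8-[(1S)-1-(2-hydroxy-3,3,5,5-tetramethyl-4,6-dioxocyclohex-1-en-1-yl)-3-methylbutyl]-5-methoxy-6-methyl-2,3-dihydro-4H-chromen-4-one (both C2 epimers) | COc1c(C)c(OCc2ccccc2)c([C@H](CC(C)C)C3=C(O)C(C)(C)C(=O)C(C)(C)C3=O)c2OC(O)CC(=O)c12 | intermediate (not isolated)
17 | 7-(benzyloxy)-8-[(1S)-1-(2-hydroxy-3,3,5,5-tetramethyl-4,6-dioxocyclohex-1-en-1-yl)-3-methylbutyl]-5-methoxy-6-methyl-4H-chromen-4-one | COc1c(C)c(OCc2ccccc2)c([C@H](CC(C)C)C3=C(O)C(C)(C)C(=O)C(C)(C)C3=O)c2occc(=O)c12 | intermediate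
18 | phenylboronic acid | OB(O)c1ccccc1 | starting material
19 | (2R)-7-(benzyloxy)-8-[(1S)-1-(2-hydroxy-3,3,5,5-tetramethyl-4,6-dioxocyclohex-1-en-1-yl)-3-methylbutyl]-5-methoxy-6-methyl-2-phenyl-2,3-dihydro-4H-chromen-4-one | COc1c(C)c(OCc2ccccc2)c([C@H](CC(C)C)C3=C(O)C(C)(C)C(=O)C(C)(C)C3=O)c2O[C@@H](c3ccccc3)CC(=O)c12 | intermediate
20 | (2R)-5,7-dihydroxy-8-[(1S)-1-(2-hydroxy-3,3,5,5-tetramethyl-4,6-dioxocyclohex-1-en-1-yl)-3-methylbutyl]-6-methyl-2-phenyl-2,3-dihydro-4H-chromen-4-one (CNP0249552.1) | Cc1c(O)c2c(c([C@H](CC(C)C)C3=C(O)C(C)(C)C(=O)C(C)(C)C3=O)c1O)O[C@@H](c1ccccc1)CC2=O | target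

Total step count: 12. Longest linear sequence: 11 steps (steps 1–4 and 6–12, from 1 to 20); step 5 is a one-step side branch. C1″ is set in step 7 and C2 in step 11; no step after step 11 uses base.

Steps most likely to fail

1. Step 6. The hindered, fully substituted enolate 9 may react through oxygen and give an enol ester, so that the C5–C4 bond is not formed. The fallback sets out from acid chloride 8 and enolate 9 and returns at 10. Reduction of 8 with LiAlH(OtBu)3 in THF at −78 °C should stop at the aldehyde (E)-3-[2,6-bis(benzyloxy)-4-methoxy-3-methylphenyl]prop-2-enal F1. Aldol addition of 9 to this aldehyde at −78 °C with a cold acetic acid quench forms the same carbon–carbon bond by carbonyl addition, which has no O-attack counterpart, and should give the allylic β-hydroxy ketone F2. Oxidation of the allylic alcohol with MnO2 in CH2Cl2 at rt should then give 10.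

2. Step 7. Facial selectivity may be poor, or the addition slow, at the hindered, electron-rich β-carbon. The fallback replaces catalyst control by auxiliary control; it sets out from 8 and returns at 12. N-Acylation of lithiated (R)-4-phenyloxazolidin-2-one (nBuLi, THF, −78 °C) with 8 should give the N-enoyl oxazolidinone F3. Addition of 11 with CuBr·SMe2 in THF/Me2S at −20 °C should take place on the magnesium-chelated s-cis imide anti to the 4-phenyl group and give the (3R)-conjugate adduct F4, which can be purified to a single diastereomer. LiOH/H2O2 in THF/H2O at 0 °C removes the auxiliary and gives the (3R)-acid F5. (COCl)2 converts it into the acid chloride F6, which acylates 9 (2 equiv, THF, −78 °C, inverse addition) to give 12. This last acylation is of the same type as step 6; if that step has needed its fallback, the aldol/oxidation sequence is used here as well.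

3. Step 11. The chelating triketone enolate may slow or stop the rhodium catalyst, or the base may erode the C2 configuration through ring opening. The fallback gives up catalyst control and relies on separation of C2 epimers, which are diastereomers because C1″ is fixed; it sets out from 15 and returns at 19. Claisen–Schmidt condensation of 15 with benzaldehyde (KOH, EtOH/H2O, rt) should give the 2′-hydroxychalcone F7. NaOAc in refluxing EtOH closes ring C by oxa-Michael addition of the only free ortho-hydroxyl and should give 19 together with its (2S)-epimer F8, to be separated by chromatography. The (2S)-epimer is returned to the same conditions, where it re-equilibrates through the chalcone, and is recycled.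

Further compounds
F1 | step 6 | (E)-3-[2,6-bis(benzyloxy)-4-methoxy-3-methylphenyl]prop-2-enal | COc1cc(OCc2ccccc2)c(/C=C/C=O)c(OCc2ccccc2)c1C
F2 | step 6 | methyl (E)-7-[2,6-bis(benzyloxy)-4-methoxy-3-methylphenyl]-5-hydroxy-2,2,4,4-tetramethyl-3-oxohept-6-enoate (racemic at C5) | COc1cc(OCc2ccccc2)c(/C=C/C(O)C(C)(C)C(=O)C(C)(C)C(=O)OC)c(OCc2ccccc2)c1C
F3 | step 7 | (4R)-3-{(E)-3-[2,6-bis(benzyloxy)-4-methoxy-3-methylphenyl]prop-2-enoyl}-4-phenyl-1,3-oxazolidin-2-one | COc1cc(OCc2ccccc2)c(/C=C/C(=O)N2[C@H](c3ccccc3)COC2=O)c(OCc2ccccc2)c1C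
F4 | step 7 | (4R)-3-{(3R)-3-[2,6-bis(benzyloxy)-4-methoxy-3-methylphenyl]-5-methylhexanoyl}-4-phenyl-1,3-oxazolidin-2-one | COc1cc(OCc2ccccc2)c([C@H](CC(C)C)CC(=O)N2[C@H](c3ccccc3)COC2=O)c(OCc2ccccc2)c1C
F5 | step 7 | (3R)-3-[2,6-bis(benzyloxy)-4-methoxy-3-methylphenyl]-5-methylhexanoic acid | COc1cc(OCc2ccccc2)c([C@H](CC(C)C)CC(=O)O)c(OCc2ccccc2)c1C
F6 | step 7 | (3R)-3-[2,6-bis(benzyloxy)-4-methoxy-3-methylphenyl]-5-methylhexanoyl chloride | COc1cc(OCc2ccccc2)c([C@H](CC(C)C)CC(=O)Cl)c(OCc2ccccc2)c1C
F7 | step 11 | 2-{(1S)-1-[6-(benzyloxy)-2-hydroxy-4-methoxy-5-methyl-3-[(E)-3-phenylprop-2-enoyl]phenyl]-3-methylbutyl}-3-hydroxy-4,4,6,6-tetramethylcyclohex-2-ene-1,5-dione | COc1c(C(=O)/C=C/c2ccccc2)c(O)c([C@H](CC(C)C)C3=C(O)C(C)(C)C(=O)C(C)(C)C3=O)c(OCc2ccccc2)c1C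
F8 | step 11 | (2S)-7-(benzyloxy)-8-[(1S)-1-(2-hydroxy-3,3,5,5-tetramethyl-4,6-dioxocyclohex-1-en-1-yl)-3-methylbutyl]-5-methoxy-6-methyl-2-phenyl-2,3-dihydro-4H-chromen-4-one | COc1c(C)c(OCc2ccccc2)c([C@H](CC(C)C)C3=C(O)C(C)(C)C(=O)C(C)(C)C3=O)c2O[C@H](c3ccccc3)CC(=O)c12
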